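The tridepside is cut at its two aryl ester bonds into a ring A acid and a ring B–C phenol. The plan rests on building pentasubstituted ring A through its C1–C2 bond. In ring A the run C2(OH)–C3(H)–C4(OMe)–C5(OMe) matches the carbonyl, CH, methoxy carbon and quaternary methoxy carbon of a cyclobutenone. The precursor is a racemic 3,4-dimethoxycyclobutenone whose quaternary carbon carries C3 of an E tert-butyl but-2-enoate. Heating opens the small ring to a dienylketene, which recloses on the ester-bearing CH. One operation should therefore deliver the whole benzoate, with all five substituents placed, both methyl ethers present and only the hydrogen-bonded 2-OH free.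

Key step: step 7

Remark 1: in each ring C1 is the carboxyl-bearing carbon, C2 carries OH and C6 carries the methyl group; the names of the ring compounds follow this numbering.
Remark 2: compounds 2, 10, 11 and 13 each hold one stereocentre and are racemic; none of these centres survives and the target is achiral.
Remark 3: dimethyl squarate, but-2-ynoic acid and orsellinic acid are taken as commercial.

Step 1
Reactants: 1 dimethyl squarate
Product: 3 3-methoxycyclobut-3-ene-1,2-dione (methyl semisquarate), via hydroxycyclobutenone 2 (not isolated)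
Conditions: LiAlH(OtBu)3 (1.05 equiv), THF, −78 to −20 °C; then aq HCl, CH2Cl2, rt
Reagents that add atoms: water, O
Why: The hindered hydride should stop after one 1,2-reduction of a squarate carbonyl, and acid then converts 2 into 3 by ionisation of the allylic carbinol, capture of water at the far end of the allyl cation (the methoxy carbon next to the carbonyl) and loss of methanol, which is the standard reduction–hydrolysis entry to semisquaric esters.

Step 2
Reactants: 4 but-2-ynoic acid
Product: 5 tert-butyl but-2-ynoate
Conditions: isobutene (excess), cat H2SO4, CH2Cl2, sealed vessel, rt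
Reagents that add atoms: isobutene, CC(C)=C
Why: Acid-catalysed tert-butyl esterification (carboxylic acid plus isobutene through the tert-butyl cation) needs no nucleophilic catalyst that could add to the ynoate, and the bulky ester later shields the carbonyl from the organomagnesium centre.

Step 3
Reactants: 5 tert-butyl but-2-ynoate
Product: 7 tert-butyl (E)-3-(tributylstannyl)but-2-enoate, via alkenylcuprate adduct 6 (not isolated)
Conditions: Bu3SnH, LiN(iPr)2, THF, 0 °C; CuSPh, −20 °C; then 5, MeOH (1.7 equiv), −78 °C
Reagents that add atoms: tributyltin hydride, CCCC[SnH](CCCC)CCCC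
Why: Stannylcupration adds tin and copper syn across the triple bond with tin on the β-carbon, and methanol present at −78 °C protonates adduct 6 with retention before it can equilibrate, so tin ends trans to the ester (E), whereas hydroiodination of the same alkyne is an anti addition that would give the unusable Z halide.

Step 4
Reactants: 7 tert-butyl (E)-3-(tributylstannyl)but-2-enoate
Product: 8 tert-butyl (E)-3-iodobut-2-enoate
Conditions: I2 (1.05 equiv), CH2Cl2, 0 °C to rt, dark; aq Na2S2O3 wash
Reagents that add atoms: iodine, II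
Why: Iododestannylation is an electrophilic ipso substitution at the sp2 carbon that proceeds with retention, so the E geometry of 7 is carried into 8.

Step 5
Reactants: 8 tert-butyl (E)-3-iodobut-2-enoate; 3 3-methoxycyclobut-3-ene-1,2-dione
Product: 10 tert-butyl (E)-3-(1-hydroxy-2-methoxy-4-oxocyclobut-2-en-1-yl)but-2-enoate (racemic), via alkenylmagnesium chloride 9 (not isolated)
Conditions: iPrMgCl·LiCl (1.05 equiv), THF, −70 °C; cannulate into 3, THF, −78 °C; sat NH4Cl at −78 °C
Reagents that add atoms: none
Why: Iodine–magnesium exchange on the electron-poor alkenyl iodide is fast at low temperature and retains geometry, the tert-butyl ester tolerates the reagent there, and 1,2-addition of 9 goes to the carbonyl of 3 that flanks the methoxy carbon because the other carbonyl is a vinylogous ester, which creates the quaternary carbinol as a racemate.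

Step 6
Reactants: 10 tert-butyl (E)-3-(1-hydroxy-2-methoxy-4-oxocyclobut-2-en-1-yl)but-2-enoate
Product: 11 tert-butyl (E)-3-(1,2-dimethoxy-4-oxocyclobut-2-en-1-yl)but-2-enoate (racemic)
Conditions: MeI (10 equiv), Ag2O (2 equiv), 4 Å sieves, MeCN, rt, dark
Reagents that add atoms: iodomethane, CI
Why: Ag2O-promoted Williamson-type O-methylation runs under essentially neutral conditions that spare the sensitive hydroxycyclobutenone, and it is a more dependable way to cap this tertiary carbinol than trapping a sluggish magnesium alkoxide in the addition flask.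

Step 7
Reactants: 11 tert-butyl (E)-3-(1,2-dimethoxy-4-oxocyclobut-2-en-1-yl)but-2-enoate
Product: 14 tert-butyl 2-hydroxy-4,5-dimethoxy-6-methylbenzoate, via dienylketene 12 (not isolated), via cyclohexadienone 13 (not isolated)
Conditions: degassed toluene (0.02 M), reflux, Ar
Reagents that add atoms: none
Why: Thermal conrotatory 4π opening cleaves the bond between the carbonyl and the quaternary carbon of 11 and gives dienylketene 12, the first stage of the Moore-type ring expansion known for 4-alkenyl-4-alkoxycyclobutenones. Ring A then closes by a thermal 6π electrocyclisation in which the ketene carbon (future C2) bonds to the ester-bearing CH (future C1), giving cyclohexadienone 13. The C1–H of 13 lies between a ketone and an ester, so enolisation to phenol 14 should be fast and irreversible, it erases the only transient stereocentre, and no stereocentre remains to be controlled. The selectivity needed is torquoselectivity: the methoxy donor on the quaternary carbon prefers outward rotation and the acceptor-substituted alkenyl group prefers inward rotation, so both preferences bring the alkene next to the ketene, and a wrongly rotated ketene can only reclose to 11. The E alkene keeps the ester outside the closing triene with only H inside, and the future C4 methoxy group pushes electron density through C5 and C6 onto C1, which matches that carbon to the electrophilic ketene carbon. The position of every substituent follows from the connectivity of 11, so no aromatic substitution regiochemistry arises.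

Step 8
Reactants: 14 tert-butyl 2-hydroxy-4,5-dimethoxy-6-methylbenzoate
Product: 15 2-hydroxy-4,5-dimethoxy-6-methylbenzoic acid
Conditions: TFA/CH2Cl2 (1:4), 0 °C to rt; evaporate cold
Reagents that add atoms: none
Why: Acidolysis of the tert-butyl ester (alkyl–oxygen cleavage through the tert-butyl cation) is indifferent to the two ortho substituents that would block saponification, and running it on the free phenol at or below room temperature avoids both an acid-labile ortho benzyl ether and protodecarboxylation.

Step 9
Reactants: 16 orsellinic acid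
Product: 17 benzyl 2,4-dihydroxy-6-methylbenzoate (benzyl orsellinate)
Conditions: BnBr (1.05 equiv), KHCO3 (1.2 equiv), DMF, rt
Reagents that add atoms: benzyl bromide, BrCc1ccccc1
Why: The weak base KHCO3 forms only the carboxylate, so SN2 alkylation with benzyl bromide gives the ester and leaves both phenols free.

Step 10
Reactants: 16 orsellinic acid
Product: 19 2,4-bis[(tert-butyldimethylsilyl)oxy]-6-methylbenzoic acid, via trisilyl derivative 18 (not isolated)
Conditions: TBSCl (3.5 equiv), imidazole (7 equiv), DMF, 40 °C; then AcOH/THF/H2O, rt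
Reagents that add atoms: tert-butyldimethylsilyl chloride, CC(C)(C)[Si](C)(C)Cl
Why: Exhaustive silylation followed by mild aqueous acid exploits the much greater lability of a silyl ester compared with aryl silyl ethers (selective solvolysis), giving a ring B acid without free hydroxyl groups in one operation.

Step 11
Reactants: 19 2,4-bis[(tert-butyldimethylsilyl)oxy]-6-methylbenzoic acid; 17 benzyl orsellinate
Product: 20 benzyl 4-({2,4-bis[(tert-butyldimethylsilyl)oxy]-6-methylbenzoyl}oxy)-2-hydroxy-6-methylbenzoate
Conditions: EDC·HCl (1.3 equiv), DMAP (0.3 equiv), CH2Cl2, 0 °C to rt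
Reagents that add atoms: none
Why: Steglich esterification should acylate the 4-OH of 17 selectively because its 2-OH is tied up in a hydrogen bond to the neighbouring ester carbonyl and is crowded by it.

Step 12
Reactants: 20 silylated ring B–C depside benzyl ester
Product: 21 benzyl 4-[(2,4-dihydroxy-6-methylbenzoyl)oxy]-2-hydroxy-6-methylbenzoate (benzyl lecanorate)
Conditions: HF·pyridine, THF, 0 °C to rt, plastic vessel
Reagents that add atoms: none
Why: Fluoride-driven desilylation under mildly acidic HF·pyridine cleaves both aryl silyl ethers without generating free phenoxide, so the depside bond and the benzyl ester should stay untouched.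

Step 13
Reactants: 15 2-hydroxy-4,5-dimethoxy-6-methylbenzoic acid; 21 benzyl lecanorate
Product: 22 benzyl 2-hydroxy-4-({2-hydroxy-4-[(2-hydroxy-4,5-dimethoxy-6-methylbenzoyl)oxy]-6-methylbenzoyl}oxy)-6-methylbenzoate
Conditions: DCC (1.1 equiv), toluene–THF, 0 °C to rt
Reagents that add atoms: none
Why: Carbodiimide depside coupling relies on the fact that the three ortho hydroxyl groups (one each in rings A, B and C) are hydrogen-bonded to their own carbonyl groups and poorly nucleophilic, so the activated ring A acid should be taken up only by the free 4-OH of ring B.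

Step 14
Reactants: 22 tridepside benzyl ester
Product: 23 2-hydroxy-4-({2-hydroxy-4-[(2-hydroxy-4,5-dimethoxy-6-methylbenzoyl)oxy]-6-methylbenzoyl}oxy)-6-methylbenzoic acid (target CNP0139469.0)
Conditions: H2 (1 atm), 10% Pd/C, EtOAc, rt
Reagents that add atoms: none
Why: Catalytic hydrogenolysis of the benzyl ester is neutral and leaves aryl esters, phenols and methyl ethers alone, which avoids the hydrolysis and decarboxylation to which depside acids are prone.

Compound list
1 | dimethyl squarate (3,4-dimethoxycyclobut-3-ene-1,2-dione) | COC1=C(OC)C(=O)C1=O | starting material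
2 | 4-hydroxy-2,3-dimethoxycyclobut-2-en-1-one (racemic) | COC1=C(OC)C(O)C1=O | intermediate
3 | 3-methoxycyclobut-3-ene-1,2-dione | COC1=CC(=O)C1=O | intermediate
4 | but-2-ynoic acid | CC#CC(=O)O | starting material
5 | tert-butyl but-2-ynoate | CC#CC(=O)OC(C)(C)C | intermediate
6 | lithium phenylthiocuprate carrying the α-carbon of tert-butyl 3-(tributylstannyl)but-2-enoate, Sn and Cu on the same side of the double bond | [Li+].CCCC[Sn](CCCC)(CCCC)/C(C)=C(\[Cu-]Sc1ccccc1)C(=O)OC(C)(C)C | intermediate
7 | tert-butyl (E)-3-(tributylstannyl)but-2-enoate | CCCC[Sn](CCCC)(CCCC)/C(C)=C/C(=O)OC(C)(C)C | intermediate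
8 | tert-butyl (E)-3-iodobut-2-enoate | I/C(C)=C/C(=O)OC(C)(C)C | intermediate
9 | tert-butyl (E)-3-(chloromagnesio)but-2-enoate | Cl[Mg]/C(C)=C/C(=O)OC(C)(C)C | intermediate
10 | tert-butyl (E)-3-(1-hydroxy-2-methoxy-4-oxocyclobut-2-en-1-yl)but-2-enoate (racemic) | COC1=CC(=O)C1(O)/C(C)=C/C(=O)OC(C)(C)C | intermediate
11 | tert-butyl (E)-3-(1,2-dimethoxy-4-oxocyclobut-2-en-1-yl)but-2-enoate (racemic) | COC1=CC(=O)C1(OC)/C(C)=C/C(=O)OC(C)(C)C | intermediate
12 | tert-butyl (2E,4Z)-4,5-dimethoxy-3-methyl-7-oxohepta-2,4,6-trienoate (dienylketene) | O=C=C/C(OC)=C(OC)\C(C)=C\C(=O)OC(C)(C)C | intermediate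
13 | tert-butyl 3,4-dimethoxy-2-methyl-6-oxocyclohexa-2,4-diene-1-carboxylate (racemic) | COC1=CC(=O)C(C(=O)OC(C)(C)C)C(C)=C1OC | intermediate
14 | tert-butyl 2-hydroxy-4,5-dimethoxy-6-methylbenzoate | COc1cc(O)c(C(=O)OC(C)(C)C)c(C)c1OC | intermediate
15 | 2-hydroxy-4,5-dimethoxy-6-methylbenzoic acid | COc1cc(O)c(C(=O)O)c(C)c1OC | intermediate
16 | orsellinic acid (2,4-dihydroxy-6-methylbenzoic acid) | Cc1cc(O)cc(O)c1C(=O)O | starting material
17 | benzyl 2,4-dihydroxy-6-methylbenzoate | Cc1cc(O)cc(O)c1C(=O)OCc1ccccc1 | intermediate
18 | tert-butyldimethylsilyl 2,4-bis[(tert-butyldimethylsilyl)oxy]-6-methylbenzoate | Cc1cc(O[Si](C)(C)C(C)(C)C)cc(O[Si](C)(C)C(C)(C)C)c1C(=O)O[Si](C)(C)C(C)(C)C | intermediate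
19 | 2,4-bis[(tert-butyldimethylsilyl)oxy]-6-methylbenzoic acid | Cc1cc(O[Si](C)(C)C(C)(C)C)cc(O[Si](C)(C)C(C)(C)C)c1C(=O)O | intermediate
20 | benzyl 4-({2,4-bis[(tert-butyldimethylsilyl)oxy]-6-methylbenzoyl}oxy)-2-hydroxy-6-methylbenzoate | Cc1cc(O[Si](C)(C)C(C)(C)C)cc(O[Si](C)(C)C(C)(C)C)c1C(=O)Oc1cc(C)c(C(=O)OCc2ccccc2)c(O)c1 | intermediate
21 | benzyl 4-[(2,4-dihydroxy-6-methylbenzoyl)oxy]-2-hydroxy-6-methylbenzoate | Cc1cc(O)cc(O)c1C(=O)Oc1cc(C)c(C(=O)OCc2ccccc2)c(O)c1 | intermediate
22 | benzyl 2-hydroxy-4-({2-hydroxy-4-[(2-hydroxy-4,5-dimethoxy-6-methylbenzoyl)oxy]-6-methylbenzoyl}oxy)-6-methylbenzoate | COc1cc(O)c(C(=O)Oc2cc(C)c(C(=O)Oc3cc(C)c(C(=O)OCc4ccccc4)c(O)c3)c(O)c2)c(C)c1OC | intermediate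
23 | 2-hydroxy-4-({2-hydroxy-4-[(2-hydroxy-4,5-dimethoxy-6-methylbenzoyl)oxy]-6-methylbenzoyl}oxy)-6-methylbenzoic acid | COc1cc(O)c(C(=O)Oc2cc(C)c(C(=O)Oc3cc(C)c(C(=O)O)c(O)c3)c(O)c2)c(C)c1OC | target

Total step count: 14
Longest linear sequence: 9 steps (steps 2, 3, 4, 5, 6, 7, 8, 13, 14)

Steps most likely to fail

**1. Step 7.**
- What may go wrong: the acceptor on the closing carbon may slow the 6π closure enough for the ketene to be lost by dimerisation or by capture of traces of water. Long heating may also strip the tert-butyl group.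
- The fallback gives up the ring expansion and makes the ring A acid by oxidising a preformed arene. It sets out from 17 and comes back at 15.
- Methylation of the unchelated 4-OH (MeI, K2CO3, acetone) should give benzyl 2-hydroxy-4-methoxy-6-methylbenzoate F1.
- Elbs persulfate oxidation (K2S2O8, aqueous NaOH, pyridine) attacks C5, the only open position para to the phenoxide. This gives potassium 3-[(benzyloxy)carbonyl]-4-hydroxy-6-methoxy-2-methylphenyl sulfate F2.
- Warm dilute HCl hydrolyses F2 to benzyl 2,5-dihydroxy-4-methoxy-6-methylbenzoate F3.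
- One equivalent of MeI with K2CO3 methylates the unchelated 5-OH to benzyl 2-hydroxy-4,5-dimethoxy-6-methylbenzoate F4.
- Hydrogenolysis (H2, 10% Pd/C) then gives 15.

**2. Step 5.**
- What may go wrong: the unchelated, ester-bearing alkenylmagnesium may self-condense or lose its E geometry before it meets 3. Attack at the methoxy carbon may also compete with 1,2-addition.
- The fallback removes the ester from the organometallic and restores the oxidation level after the ring expansion. It sets out from 8, uses 3, and comes back at 15.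
- Reduction of 8 with iBu2AlH (CH2Cl2, −78 °C) should give (E)-3-iodobut-2-en-1-ol F5.
- Silylation (TBSCl, imidazole) gives tert-butyl{[(E)-3-iodobut-2-en-1-yl]oxy}dimethylsilane F6.
- Exchange with tBuLi (2 equiv, Et2O, −78 °C) gives {4-[(tert-butyldimethylsilyl)oxy]but-2-en-2-yl}lithium F7, with lithium trans to the CH2O group.
- F7 adds to 3, and the lithium alkoxide is capped in the same flask with MeOTf to give 4-{(E)-4-[(tert-butyldimethylsilyl)oxy]but-2-en-2-yl}-3,4-dimethoxycyclobut-2-en-1-one F8.
- Refluxing toluene should convert F8 into 2-{[(tert-butyldimethylsilyl)oxy]methyl}-4,5-dimethoxy-3-methylphenol F9.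
- Bu4NF frees 2-(hydroxymethyl)-4,5-dimethoxy-3-methylphenol F10, and MnO2 oxidises the benzylic alcohol to 2-hydroxy-4,5-dimethoxy-6-methylbenzaldehyde F11.
- Pinnick oxidation (NaClO2, NaH2PO4, 2-methylbut-2-ene) then gives 15.

**3. Step 13.**
- What may go wrong: rearrangement of the activated hindered acid to an unreactive acylurea, self-acylation through its own 2-OH, or acylation at a chelated hydroxyl of 21.
- The fallback masks the ring A phenol so that a DMAP-driven coupling can be forced. It sets out from 14, uses 21, and comes back at 23.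
- Benzylation (BnBr, K2CO3, DMF, 60 °C) should give tert-butyl 2-(benzyloxy)-4,5-dimethoxy-6-methylbenzoate F12.
- 85% aqueous H3PO4 in toluene, which spares the ortho benzyl ether better than TFA, cleaves the ester to 2-(benzyloxy)-4,5-dimethoxy-6-methylbenzoic acid F13.
- EDC·HCl and DMAP with 21 give benzyl 4-({4-[(2-(benzyloxy)-4,5-dimethoxy-6-methylbenzoyl)oxy]-2-hydroxy-6-methylbenzoyl}oxy)-2-hydroxy-6-methylbenzoate F14.
- Hydrogenolysis of both benzyl groups (H2, 10% Pd/C) then gives 23.

Further compounds
F1 | step 7 | benzyl 2-hydroxy-4-methoxy-6-methylbenzoate | COc1cc(C)c(C(=O)OCc2ccccc2)c(O)c1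
F2 | step 7 | potassium 3-[(benzyloxy)carbonyl]-4-hydroxy-6-methoxy-2-methylphenyl sulfate | COc1cc(O)c(C(=O)OCc2ccccc2)c(C)c1OS(=O)(=O)[O-].[K+]
F3 | step 7 | benzyl 2,5-dihydroxy-4-methoxy-6-methylbenzoate | COc1cc(O)c(C(=O)OCc2ccccc2)c(C)c1O
F4 | step 7 | benzyl 2-hydroxy-4,5-dimethoxy-6-methylbenzoate | COc1cc(O)c(C(=O)OCc2ccccc2)c(C)c1OC
F5 | step 5 | (E)-3-iodobut-2-en-1-ol | I/C(C)=C/CO
F6 | step 5 | tert-butyl{[(E)-3-iodobut-2-en-1-yl]oxy}dimethylsilane | I/C(C)=C/CO[Si](C)(C)C(C)(C)C
F7 | step 5 | {4-[(tert-butyldimethylsilyl)oxy]but-2-en-2-yl}lithium, Li trans to CH2O | [Li]/C(C)=C/CO[Si](C)(C)C(C)(C)C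
F8 | step 5 | 4-{(E)-4-[(tert-butyldimethylsilyl)oxy]but-2-en-2-yl}-3,4-dimethoxycyclobut-2-en-1-one (racemic) | COC1=CC(=O)C1(OC)/C(C)=C/CO[Si](C)(C)C(C)(C)C
F9 | step 5 | 2-{[(tert-butyldimethylsilyl)oxy]methyl}-4,5-dimethoxy-3-methylphenol | COc1cc(O)c(CO[Si](C)(C)C(C)(C)C)c(C)c1OC
F10 | step 5 | 2-(hydroxymethyl)-4,5-dimethoxy-3-methylphenol | COc1cc(O)c(CO)c(C)c1OC
F11 | step 5 | 2-hydroxy-4,5-dimethoxy-6-methylbenzaldehyde | COc1cc(O)c(C=O)c(C)c1OC
F12 | step 13 | tert-butyl 2-(benzyloxy)-4,5-dimethoxy-6-methylbenzoate | COc1cc(OCc2ccccc2)c(C(=O)OC(C)(C)C)c(C)c1OC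
F13 | step 13 | 2-(benzyloxy)-4,5-dimethoxy-6-methylbenzoic acid | COc1cc(OCc2ccccc2)c(C(=O)O)c(C)c1OC
F14 | step 13 | benzyl 4-({4-[(2-(benzyloxy)-4,5-dimethoxy-6-methylbenzoyl)oxy]-2-hydroxy-6-methylbenzoyl}oxy)-2-hydroxy-6-methylbenzoate | COc1cc(OCc2ccccc2)c(C(=O)Oc2cc(C)c(C(=O)Oc3cc(C)c(C(=O)OCc4ccccc4)c(O)c3)c(O)c2)c(C)c1OC
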